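1. Target: (2R)-6-methoxy-2,8-dimethylchroman with a (2Z,6E)-2,6-dimethylnona-2,6-dienoic acid chain on C2. The route rests on ring A: its two oxygen substituents stand 1,4 to each other (OMe on C6, ring oxygen O1 on C8a), and C8a lies between C8 (methyl) and C4a (start of the C4–C3 tether). This is the hydroquinone monoether pattern that a methoxy(alkenyl)carbene chromium complex, one CO ligand and a terminal alkyne join up to give.
2. Last C–C bond: C2'–C3' of the side chain (chain carbons counted from C2), by hydroboration of a 2-vinylchroman and B-alkyl Suzuki–Miyaura coupling with an (E)-alkenyl iodide that already holds the (Z)-α-methyl enoate; ester hydrolysis ends the route.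
3. Ring B (second ring): O1–C2, by 6-exo opening of a (2R,3R)-epoxide at its tertiary carbon by the ring A phenol with inversion; the leftover glycol is cut back to the vinyl group.
4. Ring A (first ring): Dötz benzannulation of pentacarbonyl[(2E)-1-methoxybut-2-en-1-ylidene]chromium with the silyl-protected epoxy alkyne, making C5–C6, C4a–C8a and C8–C8a.
5. Building blocks: the epoxy alkyne comes from geranyl acetate, whose E alkene is inherited so that no E/Z mixture can erode C2 (oxidative cleavage, Ohira–Bestmann alkynylation, Sharpless epoxidation, silylation). The iodide comes from pent-4-yn-1-ol (carboalumination–iodination, oxidation, Still–Gennari olefination).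

Key step: step 6

Remark on the chemistry: the tartrate antipode in step 3 is chosen by analogy with geraniol, which gives the (2S,3S)-epoxy alcohol with L-(+)-diethyl tartrate. Compound 4 has the same substitution pattern, so D-(−)-diethyl tartrate is expected to give the 2R,3R series.

Step 1
Reactants: 1 geranyl acetate, (2E)-3,7-dimethylocta-2,6-dien-1-yl acetate
Product: 3 (2E)-3-methyl-6-oxohex-2-en-1-yl acetate, via 6,7-epoxygeranyl acetate 2 (not isolated)
Conditions: mCPBA, CH2Cl2, 0 °C; solvent exchanged for THF–H2O, then H5IO6, 0 °C → rt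
Reagents that add atoms: mCPBA (3-chloroperoxybenzoic acid), OOC(=O)c1cccc(Cl)c1
Why: The electron-rich 6,7-alkene is epoxidised ahead of the 2,3-alkene, which the allylic acetate deactivates (Prilezhaev epoxidation), and periodic acid cleaves the epoxide by way of the glycol to the aldehyde and acetone, leaving the (E)-2,3-alkene untouched.

Step 2
Reactants: 3 (2E)-3-methyl-6-oxohex-2-en-1-yl acetate
Product: 4 (2E)-3-methylhept-2-en-6-yn-1-ol
Conditions: dimethyl (1-diazo-2-oxopropyl)phosphonate, K2CO3, MeOH, 0 °C → rt
Reagents that add atoms: dimethyl (1-diazo-2-oxopropyl)phosphonate, COP(=O)(OC)C(=[N+]=[N-])C(C)=O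
Why: Seyferth–Gilbert homologation in its Ohira–Bestmann form turns the aldehyde into the terminal alkyne, and the same K2CO3/MeOH removes the allylic acetate by transesterification.

Step 3
Reactants: 4 (2E)-3-methylhept-2-en-6-yn-1-ol
Product: 5 [(2R,3R)-3-(but-3-yn-1-yl)-3-methyloxiran-2-yl]methanol
Conditions: Ti(OiPr)4 (cat.), D-(−)-diethyl tartrate (cat.), t-BuOOH (in decane), 4 Å molecular sieves, CH2Cl2, −20 °C
Reagents that add atoms: tert-butyl hydroperoxide, CC(C)(C)OO
Why: Sharpless asymmetric epoxidation of an (E)-trisubstituted allylic alcohol of the geraniol type, in which the titanium tartrate complex delivers oxygen to one alkene face, so that D-(−)-diethyl tartrate should set both epoxide centres as 2R,3R while the alkyne stays inert.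

Step 4
Reactants: 5 [(2R,3R)-3-(but-3-yn-1-yl)-3-methyloxiran-2-yl]methanol
Product: 6 tert-butyl{[(2R,3R)-3-(but-3-yn-1-yl)-3-methyloxiran-2-yl]methoxy}dimethylsilane
Conditions: TBSCl, imidazole, DMF, 0 °C → rt
Reagents that add atoms: tert-butyldimethylsilyl chloride, CC(C)(C)[Si](C)(C)Cl
Why: Routine silylation of a primary alcohol, which takes away the Payne rearrangement pathway and keeps a free hydroxyl out of the benzannulation.

Step 5
Reactants: 7 (E)-1-bromoprop-1-ene; 8 Cr(CO)6
Product: 11 pentacarbonyl[(2E)-1-methoxybut-2-en-1-ylidene]chromium, via (E)-prop-1-enyllithium 9 (not isolated), via lithium acylchromate 10 (not isolated)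
Conditions: t-BuLi (2 equiv), Et2O, −78 °C; Cr(CO)6, Et2O, −78 °C → rt; then Me3OBF4, CH2Cl2, 0 °C → rt
Reagents that add atoms: trimethyloxonium tetrafluoroborate, C[O+](C)C.F[B-](F)(F)F
Why: Fischer carbene synthesis, consisting of bromine–lithium exchange with retention of alkene geometry, addition of the alkenyllithium to a CO ligand of Cr(CO)6 and O-methylation of the acylchromate by the oxonium salt.

Step 6
Reactants: 6 tert-butyl{[(2R,3R)-3-(but-3-yn-1-yl)-3-methyloxiran-2-yl]methoxy}dimethylsilane; 11 pentacarbonyl[(2E)-1-methoxybut-2-en-1-ylidene]chromium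
Product: 13 2-{2-[(2R,3R)-3-({[tert-butyl(dimethyl)silyl]oxy}methyl)-2-methyloxiran-2-yl]ethyl}-4-methoxy-6-methylphenol, via tricarbonylchromium arene complex 12 (not isolated)
Conditions: 11 (1.3 equiv), THF (degassed), 50 °C, argon; then air, Et2O, rt, daylight; filtration through silica
Reagents that add atoms: none
Why: Warming expels one CO from 11, the terminal alkyne of 6 takes the free site and inserts into the Cr=C bond so that its CH carbon joins the former carbene carbon (C5–C6) and its substituted carbon becomes the new chromium-bound carbene; migration of a CO ligand onto that carbon (C4a–C8a) gives a chromium-held dienylketene. Ring A then closes by 6π electrocyclisation of the ketene carbon onto the β-carbon of the propenyl group (C8–C8a), and enolisation of the cyclohexadienone gives the 4-methoxyphenol, first as its Cr(CO)3 complex 12, which air sets free. The closest known reaction is the Dötz benzannulation of alkenyl(alkoxy)carbene chromium complexes with terminal alkyl alkynes, used here on an alkyne that carries a remote silyl-protected epoxy alcohol. No stereocentre is made; the two epoxide centres only have to survive neutral, aprotic THF at 50 °C, which the absence of acid and the silyl cap on the primary hydroxyl should allow. The selectivity needed is the direction of alkyne insertion (chain next to the new OH, H next to OMe), and the size difference between H and the CH2CH2 chain on the alkyne secures it; the propenyl geometry is lost on aromatisation, and demetalation by air, not by a strong oxidant, keeps the hydroquinone monoether from going on to the quinone.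

Step 7
Reactants: 13 2-{2-[(2R,3R)-3-({[tert-butyl(dimethyl)silyl]oxy}methyl)-2-methyloxiran-2-yl]ethyl}-4-methoxy-6-methylphenol
Product: 15 (1R)-1-[(2S)-6-methoxy-2,8-dimethyl-3,4-dihydro-2H-chromen-2-yl]ethane-1,2-diol, via silyl ether chroman 14 (not isolated)
Conditions: CSA (cat.), CH2Cl2, 0 °C → rt; then MeOH, rt
Reagents that add atoms: none
Why: Acid activation lets the phenol open the epoxide at its tertiary carbon in a 6-exo-tet closure (favoured by ring size and by the better stabilised carbon) with inversion, which sets C2 of ring B from the Sharpless-derived centre, and methanol with the same acid then cleaves the primary silyl ether.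

Step 8
Reactants: 15 (1R)-1-[(2S)-6-methoxy-2,8-dimethyl-3,4-dihydro-2H-chromen-2-yl]ethane-1,2-diol
Product: 16 (2S)-6-methoxy-2,8-dimethyl-3,4-dihydro-2H-chromene-2-carbaldehyde
Conditions: NaIO4, THF–H2O, 0 °C → rt
Reagents that add atoms: none
Why: Malaprade glycol cleavage removes the CH2OH carbon as formaldehyde, and the aldehyde formed has no α-hydrogen, so C2 cannot epimerise.

Step 9
Reactants: 16 (2S)-6-methoxy-2,8-dimethyl-3,4-dihydro-2H-chromene-2-carbaldehyde
Product: 17 (2S)-2-ethenyl-6-methoxy-2,8-dimethyl-3,4-dihydro-2H-chromene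
Conditions: Ph3PCH3Br, KOtBu, THF, 0 °C → rt
Reagents that add atoms: methyltriphenylphosphonium bromide, C[P+](c1ccccc1)(c1ccccc1)c1ccccc1.[Br-]
Why: Wittig methylenation of a non-enolisable aldehyde with the unstabilised ylide gives the vinyl group without touching C2.

Step 10
Reactants: 18 pent-4-yn-1-ol
Product: 20 (4E)-5-iodo-4-methylpent-4-en-1-ol, via alkenylalane 19 (not isolated)
Conditions: AlMe3 (3 equiv), Cp2ZrCl2 (0.25 equiv), CH2Cl2, 0 °C → rt; then I2, THF, −30 → 0 °C; aq. K2CO3 work-up
Reagents that add atoms: trimethylaluminium, C[Al](C)C; iodine, II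
Why: Negishi zirconium-catalysed carboalumination adds methyl and aluminium syn across the terminal alkyne with methyl on the internal carbon, and iodinolysis of the C–Al bond with retention fixes the (E)-alkenyl iodide that becomes the C6'=C7' alkene of the target.

Step 11
Reactants: 20 (4E)-5-iodo-4-methylpent-4-en-1-ol
Product: 21 (4E)-5-iodo-4-methylpent-4-enal
Conditions: PhI(OAc)2, TEMPO (cat.), CH2Cl2, rt
Reagents that add atoms: none
Why: TEMPO-catalysed oxidation with PhI(OAc)2 stops at the aldehyde and leaves the alkenyl iodide alone.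

Step 12
Reactants: 21 (4E)-5-iodo-4-methylpent-4-enal
Product: 22 ethyl (2Z,6E)-7-iodo-2,6-dimethylhepta-2,6-dienoate
Conditions: ethyl 2-[bis(2,2,2-trifluoroethoxy)phosphoryl]propanoate, KN(SiMe3)2, 18-crown-6, THF, −78 °C
Reagents that add atoms: ethyl 2-[bis(2,2,2-trifluoroethoxy)phosphoryl]propanoate, CCOC(=O)C(C)P(=O)(OCC(F)(F)F)OCC(F)(F)F
Why: Still–Gennari variant of the Horner–Wadsworth–Emmons reaction, in which the electron-poor phosphonate with a crown-separated potassium ion eliminates quickly from the kinetic adduct and should place the ester cis to the chain, the Z geometry that the target has at its acid-bearing alkene.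

Step 13
Reactants: 17 (2S)-2-ethenyl-6-methoxy-2,8-dimethyl-3,4-dihydro-2H-chromene; 22 ethyl (2Z,6E)-7-iodo-2,6-dimethylhepta-2,6-dienoate
Product: 24 ethyl (2Z,6E)-9-[(2R)-6-methoxy-2,8-dimethyl-3,4-dihydro-2H-chromen-2-yl]-2,6-dimethylnona-2,6-dienoate, via B-alkyl-9-BBN 23 (not isolated)
Conditions: 9-BBN (0.5 M in THF), 0 °C → rt; then 22, Pd(dppf)Cl2 (cat.), AsPh3 (cat.), aq. K3PO4, DMF, rt
Reagents that add atoms: none
Why: Anti-Markovnikov hydroboration of the vinyl group with 9-BBN followed by B-alkyl Suzuki–Miyaura coupling with the alkenyl iodide, which keeps the iodide geometry and tolerates the ester under phosphate base; C2 is not involved, and its descriptor changes from S to R only because the substituent priorities change.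

Step 14
Reactants: 24 ethyl (2Z,6E)-9-[(2R)-6-methoxy-2,8-dimethyl-3,4-dihydro-2H-chromen-2-yl]-2,6-dimethylnona-2,6-dienoate
Product: 25 (2Z,6E)-9-[(2R)-6-methoxy-2,8-dimethyl-3,4-dihydro-2H-chromen-2-yl]-2,6-dimethylnona-2,6-dienoic acid
Conditions: LiOH·H2O, THF–EtOH–H2O, rt → 40 °C; then 1 M HCl to pH 3
Reagents that add atoms: lithium hydroxide, [Li+].[OH-]
Why: Saponification of the ethyl ester under conditions mild enough that the (Z)-α-methyl enoate should not isomerise, while the chroman centre, which has no acidic hydrogen, is untouched.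

Compound list
1 | geranyl acetate, (2E)-3,7-dimethylocta-2,6-dien-1-yl acetate | CC(C)=CCC/C(C)=C/COC(C)=O | starting material
2 | 6,7-epoxygeranyl acetate, (2E)-5-(3,3-dimethyloxiran-2-yl)-3-methylpent-2-en-1-yl acetate (racemic at the epoxide) | CC1(C)OC1CC/C(C)=C/COC(C)=O | intermediate
3 | (2E)-3-methyl-6-oxohex-2-en-1-yl acetate | O=CCC/C(C)=C/COC(C)=O | intermediate
4 | (2E)-3-methylhept-2-en-6-yn-1-ol | C#CCC/C(C)=C/CO | intermediate
5 | [(2R,3R)-3-(but-3-yn-1-yl)-3-methyloxiran-2-yl]methanol | C#CCC[C@@]1(C)O[C@@H]1CO | intermediate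
6 | tert-butyl{[(2R,3R)-3-(but-3-yn-1-yl)-3-methyloxiran-2-yl]methoxy}dimethylsilane | C#CCC[C@@]1(C)O[C@@H]1CO[Si](C)(C)C(C)(C)C | intermediate
7 | (E)-1-bromoprop-1-ene | C/C=C/Br | starting material
8 | hexacarbonylchromium, Cr(CO)6 | O=C=[Cr](=C=O)(=C=O)(=C=O)(=C=O)=C=O | starting material
9 | (E)-prop-1-enyllithium | C/C=C/[Li] | intermediate
10 | lithium pentacarbonyl[(2E)-1-oxidobut-2-en-1-ylidene]chromate (lithium acylchromate) | [Li+].C/C=C/C([O-])=[Cr](=C=O)(=C=O)(=C=O)(=C=O)=C=O | intermediate
11 | pentacarbonyl[(2E)-1-methoxybut-2-en-1-ylidene]chromium | C/C=C/C(OC)=[Cr](=C=O)(=C=O)(=C=O)(=C=O)=C=O | intermediate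
12 | tricarbonyl(η6-arene)chromium complex of phenol 13, Cr(CO)3 bound to ring A | COc1cc(C)c(O)c(c1)CC[C@@]1(C)O[C@@H]1CO[Si](C)(C)C(C)(C)C.O=C=[Cr](=C=O)=C=O | intermediate
13 | 2-{2-[(2R,3R)-3-({[tert-butyl(dimethyl)silyl]oxy}methyl)-2-methyloxiran-2-yl]ethyl}-4-methoxy-6-methylphenol | COc1cc(C)c(O)c(c1)CC[C@@]1(C)O[C@@H]1CO[Si](C)(C)C(C)(C)C | intermediate
14 | (1R)-2-{[tert-butyl(dimethyl)silyl]oxy}-1-[(2S)-6-methoxy-2,8-dimethyl-3,4-dihydro-2H-chromen-2-yl]ethan-1-ol | COc1cc(C)c2c(c1)CC[C@]([C@H](O)CO[Si](C)(C)C(C)(C)C)(C)O2 | intermediate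
15 | (1R)-1-[(2S)-6-methoxy-2,8-dimethyl-3,4-dihydro-2H-chromen-2-yl]ethane-1,2-diol | COc1cc(C)c2c(c1)CC[C@]([C@H](O)CO)(C)O2 | intermediate
16 | (2S)-6-methoxy-2,8-dimethyl-3,4-dihydro-2H-chromene-2-carbaldehyde | COc1cc(C)c2c(c1)CC[C@](C=O)(C)O2 | intermediate
17 | (2S)-2-ethenyl-6-methoxy-2,8-dimethyl-3,4-dihydro-2H-chromene | COc1cc(C)c2c(c1)CC[C@](C=C)(C)O2 | intermediate
18 | pent-4-yn-1-ol | C#CCCCO | starting material
19 | {[(4E)-5-(dimethylalumanyl)-4-methylpent-4-en-1-yl]oxy}dimethylalumane (alkenylalane) | C[Al](C)OCCC/C(C)=C/[Al](C)C | intermediate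
20 | (4E)-5-iodo-4-methylpent-4-en-1-ol | OCCC/C(C)=C/I | intermediate
21 | (4E)-5-iodo-4-methylpent-4-enal | O=CCC/C(C)=C/I | intermediate
22 | ethyl (2Z,6E)-7-iodo-2,6-dimethylhepta-2,6-dienoate | I/C=C(\C)CC/C=C(/C)C(=O)OCC | intermediate
23 | 9-{2-[(2R)-6-methoxy-2,8-dimethyl-3,4-dihydro-2H-chromen-2-yl]ethyl}-9-borabicyclo[3.3.1]nonane | COc1cc(C)c2c(c1)CC[C@](CCB1C3CCCC1CCC3)(C)O2 | intermediate
24 | ethyl (2Z,6E)-9-[(2R)-6-methoxy-2,8-dimethyl-3,4-dihydro-2H-chromen-2-yl]-2,6-dimethylnona-2,6-dienoate | COc1cc(C)c2c(c1)CC[C@@](C)(CC/C=C(\C)CC/C=C(/C)C(=O)OCC)O2 | intermediate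
25 | (2Z,6E)-9-[(2R)-6-methoxy-2,8-dimethyl-3,4-dihydro-2H-chromen-2-yl]-2,6-dimethylnona-2,6-dienoic acid | COc1cc(C)c2c(c1)CC[C@@](C)(CC/C=C(\C)CC/C=C(/C)C(=O)O)O2 | target

Total step count: 14. Longest linear sequence: 10 steps (steps 1, 2, 3, 4, 6, 7, 8, 9, 13, 14).

Steps most likely to fail

Step 6 (benzannulation). The epoxide may be opened early and without control, by the new phenol while it is still bound to chromium or by chromium Lewis acids at 50 °C. Alkyne insertion may also be sluggish, so that the carbene complex decomposes first. A clean closure in the flask would do no harm, since 14 is the next intermediate. The fallback sets the stereocentre after ring A instead of before. It sets out from 4, which methyl chloroformate and pyridine in CH2Cl2 turn into (2E)-3-methylhept-2-en-6-yn-1-yl methyl carbonate F1. Benzannulation of F1 with 11 under the conditions of step 6 would give first the tricarbonylchromium arene complex F2 and, after air demetalation, (2E)-5-(2-hydroxy-5-methoxy-3-methylphenyl)-3-methylpent-2-en-1-yl methyl carbonate F3; this alkyne partner has no acid-sensitive group. Zerovalent palladium from Pd2(dba)3·CHCl3, with the C2-symmetric bis(2-diphenylphosphinobenzamide) ligand of trans-1,2-diaminocyclohexane and AcOH in CH2Cl2, then ionises the carbonate. The phenol closes ring B at the more substituted allyl terminus (asymmetric Tsuji–Trost etherification, 6-exo). The ligand antipode is chosen on a model substrate so that the S centre results. The fallback comes back to the route at 17.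

Step 7 (closure of ring B). Ionisation at the tertiary carbon ahead of C–O bond formation would erode the configuration at C2. Attack at the secondary carbon (7-endo) or a hydride shift of the activated epoxide (Meinwald rearrangement) may also compete. The fallback replaces acid activation of the silyl ether by a metal-templated opening of the free epoxy alcohol. It sets out from 13, which Bu4NF in THF at 0 °C converts into 2-{2-[(2R,3R)-3-(hydroxymethyl)-2-methyloxiran-2-yl]ethyl}-4-methoxy-6-methylphenol F4. Ti(OiPr)4 (1.5 equiv) in CH2Cl2 at rt then binds the epoxy alkoxide and the phenoxide on one titanium centre and directs the phenoxide to C3 of the 2,3-epoxy alcohol, the tertiary carbon, with inversion (titanium-mediated C3-selective opening of 2,3-epoxy alcohols). The fallback comes back at 15.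

Step 13 (hydroboration and cross-coupling). Transmetalation of the β-branched alkylborane may be slow, so that protodeboronation and homocoupling of the iodide take over, and the aqueous base may hydrolyse the ester. The fallback uses an organozinc in place of the organoborane and needs no aqueous base. It sets out from 17: 9-BBN and then NaOH/H2O2 give 2-[(2S)-6-methoxy-2,8-dimethyl-3,4-dihydro-2H-chromen-2-yl]ethan-1-ol F5 by way of 23. PPh3, I2 and imidazole in CH2Cl2 give (2S)-2-(2-iodoethyl)-6-methoxy-2,8-dimethyl-3,4-dihydro-2H-chromene F6. Zinc dust and LiCl in THF insert into the C–I bond to give {2-[(2S)-6-methoxy-2,8-dimethyl-3,4-dihydro-2H-chromen-2-yl]ethyl}(iodo)zinc F7, which couples with 22 under Pd(PPh3)4 catalysis in THF (Negishi coupling). The fallback comes back at 24.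

Further compounds
F1 | step 6 | (2E)-3-methylhept-2-en-6-yn-1-yl methyl carbonate | C#CCC/C(C)=C/COC(=O)OC
F2 | step 6 | tricarbonyl(η6-arene)chromium complex of F3 | COc1cc(C)c(O)c(c1)CC/C(C)=C/COC(=O)OC.O=C=[Cr](=C=O)=C=O
F3 | step 6 | (2E)-5-(2-hydroxy-5-methoxy-3-methylphenyl)-3-methylpent-2-en-1-yl methyl carbonate | COc1cc(C)c(O)c(c1)CC/C(C)=C/COC(=O)OC
F4 | step 7 | 2-{2-[(2R,3R)-3-(hydroxymethyl)-2-methyloxiran-2-yl]ethyl}-4-methoxy-6-methylphenol | COc1cc(C)c(O)c(c1)CC[C@@]1(C)O[C@@H]1CO
F5 | step 13 | 2-[(2S)-6-methoxy-2,8-dimethyl-3,4-dihydro-2H-chromen-2-yl]ethan-1-ol | COc1cc(C)c2c(c1)CC[C@@](C)(CCO)O2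
F6 | step 13 | (2S)-2-(2-iodoethyl)-6-methoxy-2,8-dimethyl-3,4-dihydro-2H-chromene | COc1cc(C)c2c(c1)CC[C@@](C)(CCI)O2
F7 | step 13 | {2-[(2S)-6-methoxy-2,8-dimethyl-3,4-dihydro-2H-chromen-2-yl]ethyl}(iodo)zinc | COc1cc(C)c2c(c1)CC[C@@](C)(CC[Zn]I)O2
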